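## Analysis of the target

Target 24 is a 2,3-dimethyl-2,3-dihydrochromene-4,7-dione, numbered O1, C2, C3, C4, C4a, C5, C6, C7, C8, C8a. Ring A (C4a, C5–C8, C8a) is a dearomatised acylphloroglucinol with the C7 ketone, the enolic C5 hydroxyl and the C4a=C8a double bond. Ring B (O1, C2, C3, C4, C4a, C8a) is a dihydropyranone whose C4 ketone completes an enolised β-triketone.

There are six stereocentres. C2 (R) and C3 (R) are adjacent and trans. The quaternary C8 (R) carries a prenyl and a cyclobutylmethyl group. The side-chain carbon on C6 (S) carries the pentyl group and the CH2CO2H arm. The two cyclobutane carbons (1R,3S, cis) are those of the pinane family. Only C2 and C3 can control one another; C8, the side-chain centre and the cyclobutane are insulated by sp2 carbons or methylene groups, so each must be bought or set by a reagent.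

The sensitive points are these. C3 is epimerisable. Ring B can open under base by β-elimination of O1 from the C3 enolate, which would scramble C2. The isopropenyl and prenyl alkenes and the cyclobutylcarbinyl position do not tolerate strong acid. The triketone is an ambident O/C nucleophile. The acid arm lactonises readily onto O5.

The difficulty is that ring A descends from a symmetric phloroglucinol. Three oxygens (O1, O5, O7) and three carbons (C4a, C6, C8) must be told apart, and the C8 quaternary centre must be created with no stereocentre nearby.

The strategy rests on two features. First, the C4 carbonyl carbon is bonded to C4a and to C3, and C3 is β to O1. A formyl group on C4a and a but-3-en-2-yl group on O1 therefore hold every atom of ring B, with C2 as a purchased carbinol centre and C3 created when the aldehyde C–H adds across the alkene. Second, the acid arm on C6 reaches O5. In the aromatic series O5, C6 and the side chain form a 4-pentyl-dihydrocoumarin (ring C) that hides the acid, masks O5 and leaves C4a as the one ring carbon between two different oxygens.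

## Retrosynthetic reasoning

**24 ⇒ 23.** The first bond remade backwards is the ester bond between the side-chain carboxyl carbon and O5. Closing it gives the enol lactone 23, in which the acid is protected without a protecting group and O5 can no longer act as a nucleophile. The forward step only has to hydrolyse a very labile enol ester (a vinylogous anhydride) without opening ring B.

**23 ⇒ 22.** The C8–prenyl bond is cut, which re-aromatises ring A to the phenol 22. Prenyl, not cyclobutylmethyl, is removed here because only the allylic group can be delivered by a chiral metal-bound electrophile; the cyclobutylmethyl group is a β-branched primary alkyl that would not alkylate a hindered carbon. The forward step has to give C- rather than O-alkylation, attack at C8 rather than C6, and one face of C8. The lactone helps with the first two: O5 is acylated, and C6 carries a ring-bound secondary carbon. The face must come from the catalyst.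

**22 ⇒ 14 + 20 (through 21).** The C8–CH2 bond is cut. In 14, C8 is the only unsubstituted ring carbon and it lies ortho to the one free hydroxyl (O7), so an aldehyde can be delivered there through a boron template and the benzylic oxygen then removed reductively. This makes the route convergent: the cyclobutane arrives as aldehyde 20 with both of its stereocentres.

**20 ⇒ 19 ⇒ 18 ⇒ 17 ⇒ 16 ⇒ 15.** The aldehyde goes back through its ester to the methyl ketone 17, the acid 16 and the bicyclic enone 15. Cleaving the enone double bond of 15 with loss of one carbon leaves a cis-1,3-disubstituted 2,2-dimethylcyclobutane with the right absolute configuration. The forward steps must not epimerise the carbon next to the acetyl group, so the methylenation has to be non-basic.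

**14 ⇒ 13.** The O7 hydroxyl is protected as its methoxymethyl ether. The group is needed earlier to tell O7 from O1 and can be removed with aqueous acid, which the lactone tolerates.

**13 ⇒ 11 (through 12); the key disconnection.** The C3–C4 bond is cut, opening ring B to the aldehyde 11 with an (R)-but-3-en-2-yl ether on O1. This is the cut that uses the first structural feature. It removes a ring, a skeletal bond and the C3 stereocentre in one isomerisation, and 11 contains nothing but an aldehyde, a terminal alkene and spectators. The forward step must reverse the polarity of the formyl carbon and add it to the internal alkene carbon; C3 can be corrected afterwards because it is α to the new ketone.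

**11 ⇒ 9 + 10; 9 ⇒ 8 ⇒ 7 ⇒ 6.** The ether C–O bond is cut to the phenol 9 and the carbinol 10, joined forwards with inversion. 9 comes from the dihydroxy aldehyde 8 by protection of the hydroxyl para to the formyl group (the other is chelated). 8 comes from 6 through the iminium salt 7 by introduction of one carbon at the position between the lactone oxygen and a hydroxyl.

**6 ⇒ 5 ⇒ 4 ⇒ 3 ⇒ 1 + 2.** The side-chain stereocentre is traced to the conjugate reduction of the coumarin 3, whose phenols are silylated in the flask (4) and whose reduced form is held as the boron enolate 5. 3 is the condensation product of the symmetric triol 1 with the β-keto ester 2, where symmetry removes any regiochemical question.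

## Alternatives that were turned down

**Alternative 1: ring A built last by Dieckmann closure.**
- Disconnection: the C6–C7 bond of ring A. The precursor A2 is a preformed dihydropyranone carrying on C4a the 3-oxoacyl chain (C5 ketone, C6 methylene, pentyl stereocentre, ester arm) and on C8a the quaternary C8 with prenyl, cyclobutylmethyl and the C7 methyl ester.
- Forward key step: a strong amide base deprotonates C6 and the enolate attacks the C7 ester, giving A1, the methyl ester of 24.
- For it: ring A is never aromatic. The problems the chosen route has at C8 (C versus O, C8 versus C6) do not exist, and the condensation is a classical reaction that delivers the enolised triketone directly. On this point it is stronger.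
- Against it: the difficulty moves into A2. C8 must be made as an acyclic all-carbon quaternary centre with the same absence of nearby stereocentres, and then attached to a fully substituted vinylogous ester. The C7 ester sits on a quaternary carbon and is a poor electrophile. The base that closes the ring can also remove the C3 proton and open ring B by β-elimination. A2 would take a long linear sequence.
- Comparison: the chosen route buys ring A as an arene, makes ring B by one isomerisation, and accepts a catalyst-controlled dearomatisation at C8 as the price.

**Alternative 2: carbonylative lactonisation of a symmetric alkenylphloroglucinol.**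
- Disconnection: the CH2–C(=O) bond and the acyl–oxygen bond of ring C, back to the triol A4 and carbon monoxide (A5).
- Forward key step: a chiral palladium hydride adds across the 1,1-disubstituted alkene of A4 with the metal on the terminal carbon, A5 inserts and a neighbouring hydroxyl captures the acyl group. The product A3 is the same compound as 6.
- For it: A4 is symmetric, so no regiochemistry arises. Ring C and its stereocentre form in one catalytic step. No hydride reagent is involved, so neither over-reduction of the lactone nor transient protection of the phenols is an issue. On these points it is equal or stronger.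
- Against it: A4 is an electron-rich α-alkylstyrene with three free phenols. It is prone to acid-induced cyclisation and oligomerisation and to migration of the double bond into the chain under the same metal hydride. The catalyst must distinguish the faces of a 1,1-disubstituted alkene and must also enforce anti-Markovnikov insertion. A4 needs at least two steps from 1.
- Comparison: it stops at 6 and answers neither ring B nor C8, so it is only another entry to an early intermediate. The chosen route reaches 6 from 1 in two steps by well-precedented chemistry.

**Alternative 3: the acid chain installed last by carbene annulation.**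
- Disconnection: the C6–CH bond and the O5–acyl bond, back to the dearomatised triketone A8 (no substituent on C6) and oct-2-ynal (A7).
- Forward key step: a chiral carbene turns A7 into an unsaturated acyl azolium, C6 of A8 adds to its β-carbon and the enol oxygen is acylated. The product A6 is the same compound as 23.
- For it: the side chain and its stereocentre arrive in one catalytic step on the finished core, and the reaction type is well known for stable enols. Acylation at O5 or O7 would not matter, since both lactones hydrolyse to 24. In convergence it is stronger.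
- Against it: A8 has to be made first. With C6 unsubstituted and O5 free, both the reductive alkylation and the dearomative prenylation lose the regiochemical bias that the lactone provides in the chosen route (two nucleophilic ring carbons, two free hydroxyls). The side-chain centre is then set on the most valuable intermediate, by an intermolecular step with an aliphatic ynal in which O-acylation of the triketone competes, and the catalyst must override whatever bias the distant C8 centre exerts. The alternative also leaves open how ring B is made.
- Comparison: the chosen route sets the side-chain centre on cheap material, carries the acid as ring C, which also protects and directs, and uses carbene catalysis for an intramolecular step with one aldehyde and one alkene.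

Key step: step 6

Remark on the chemistry: the sense of induction of the three chiral catalysts (copper hydride ligand in step 2, triazolium in step 6, palladium ligand in step 13) cannot be fixed on paper; in steps 2 and 13 the antipode named is the one assumed to be matched, and its mirror image is meant if the first run shows the opposite sense. In step 6 the matched enantiomer is chosen by trial.

Remark on names: compounds 3–11 are named with coumarin (chroman-2-one) locants. The tricycles 12–14 and 21–23 are named as pyrano[2,3-f]chromenes, in which C4 is the pentyl centre, C5 and C6 are C7 and C8 of the target, O7 is O1, C8 is C2, C9 is C3 and C10 is C4. In the discussion of steps 6–14 the target locants are used.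

## Route

Step 1
Reactants: 1 benzene-1,3,5-triol (phloroglucinol); 2 ethyl 3-oxooctanoate
Product: 3 5,7-dihydroxy-4-pentyl-2H-chromen-2-one
Conditions: concd H2SO4, 0 °C → rt
Reagents that add atoms: none
Why: Pechmann condensation (transesterification, intramolecular hydroxyalkylation, dehydration); 1 is symmetric, so only one coumarin can form, and the ketone carbon of 2 becomes C4 with its pentyl group.

Step 2
Reactants: 3 5,7-dihydroxy-4-pentyl-2H-chromen-2-one
Product: 6 (4S)-5,7-dihydroxy-4-pentylchroman-2-one, via bis(trimethylsilyl) ether 4 (not isolated), via boron enolate 5 (not isolated)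
Conditions: (Me3Si)2NH, MeCN, 60 °C, then evaporation; CuCl (5 mol %), NaOt-Bu (5 mol %), (R)-DTBM-SEGPHOS (5.5 mol %), pinacolborane (1.3 equiv), toluene, 0 °C → rt; then 1 M HCl, THF, rt
Reagents that add atoms: none
Why: Copper hydride-catalysed asymmetric conjugate reduction (1,4-hydroboration) of a coumarin: the phenols are silylated in the flask so that they do not quench the hydride, the ligand-bound copper hydride delivers hydride to one face of C4, and the copper enolate is trapped by the borane as 5, which cannot be reduced further to a lactol; acid work-up frees lactone and phenols, and the (4S) centre is set by the ligand.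

Step 3
Reactants: 6 (4S)-5,7-dihydroxy-4-pentylchroman-2-one
Product: 8 (4S)-5,7-dihydroxy-2-oxo-4-pentylchromane-8-carbaldehyde, via iminium chloride 7 (not isolated)
Conditions: POCl3 (1.2 equiv), DMF (3 equiv), MeCN, 0 °C → rt; then H2O, 40 °C
Reagents that add atoms: N,N-dimethylformamide, CN(C)C=O; water, O
Why: Vilsmeier–Haack formylation; C8 is para to the C5 hydroxyl and ortho to the C7 hydroxyl, the pattern the chloroiminium electrophile prefers in partly O-substituted phloroglucinols, whereas C6 lies between two hydroxyls; the conditions are not nucleophilic, so the aryl lactone and the C4 centre should be untouched.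

Step 4
Reactants: 8 (4S)-5,7-dihydroxy-2-oxo-4-pentylchromane-8-carbaldehyde
Product: 9 (4S)-7-hydroxy-5-(methoxymethoxy)-2-oxo-4-pentylchromane-8-carbaldehyde
Conditions: MeOCH2Cl (1.05 equiv), i-Pr2NEt, CH2Cl2, 0 °C
Reagents that add atoms: chloromethyl methyl ether, COCCl
Why: O-alkylation of the more acidic, non-chelated hydroxyl para to the formyl group; the C7 hydroxyl is held in a hydrogen bond to the aldehyde and should react much more slowly with one equivalent of reagent.

Step 5
Reactants: 9 (4S)-7-hydroxy-5-(methoxymethoxy)-2-oxo-4-pentylchromane-8-carbaldehyde; 10 (S)-but-3-en-2-ol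
Product: 11 (4S)-7-[(2R)-but-3-en-2-yloxy]-5-(methoxymethoxy)-2-oxo-4-pentylchromane-8-carbaldehyde
Conditions: PPh3, diisopropyl azodicarboxylate, toluene, 0 °C → rt
Reagents that add atoms: none
Why: Mitsunobu etherification; the chelated phenol is acidic enough to protonate the betaine, and SN2 displacement on the alkoxyphosphonium ion inverts the carbinol carbon to give the (R) ether, which becomes C2; the neutral conditions spare the lactone, and the SN2' crotyl ether expected as a minor by-product is a separable constitutional isomer.

Step 6
Reactants: 11 (4S)-7-[(2R)-but-3-en-2-yloxy]-5-(methoxymethoxy)-2-oxo-4-pentylchromane-8-carbaldehyde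
Product: 13 (4S,8R,9R)-5-(methoxymethoxy)-8,9-dimethyl-4-pentyl-3,4,8,9-tetrahydro-2H,10H-pyrano[2,3-f]chromene-2,10-dione, via cis-chromanone 12 (not isolated)
Conditions: cis-2-mesityl-5a,10b-dihydro-4H,6H-indeno[2,1-b][1,2,4]triazolo[4,3-d][1,4]oxazin-2-ium chloride (15 mol %, matched enantiomer), DBU (10 mol %), 1,4-dioxane, 80 °C; then Et3N, CH2Cl2, rt
Reagents that add atoms: none
Why: The free carbene adds to the formyl group and proton transfer gives the enaminol (Breslow intermediate), in which the former aldehyde carbon is nucleophilic. That carbon bonds to the internal alkene carbon while the enol proton passes to the terminal CH2 in one concerted, Conia-ene-like event, and loss of the carbene from the resulting alkoxide gives the C4 ketone. The closest known reaction type is the carbene-catalysed intramolecular hydroacylation of unactivated alkenes that turns 2-allyloxybenzaldehydes into 3-methylchroman-4-ones. Ring B closes in the 6-exo-trig mode: the C3–C4 bond forms and the terminal carbon stays outside the ring as the C3 methyl. C2 is the inverted carbinol carbon of 10 and takes no part. C3 is new; kinetically it is set by a chair-like transition state with the C2 methyl pseudo-equatorial, reinforced by the chiral triazolium, and thermodynamically it is secured because it is α to the ketone, so triethylamine converts whatever cis isomer 12 forms into the trans isomer 13 with both methyls pseudo-equatorial. Only one aldehyde and one alkene are present, and the formyl carbon sits between the ether oxygen and the lactone oxygen, so only one six-membered ring can form and benzoin self-condensation is sterically suppressed. Additions of the carbene or of the enaminol to the aryl lactone are reversible, whereas the hydroacylation is not. The temperature of 80 °C and the sub-stoichiometric base are chosen to keep the [3,3] shift of the aryl butenyl ether and β-elimination opening of ring B slow.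

Step 7
Reactants: 13 (4S,8R,9R)-5-(methoxymethoxy)-8,9-dimethyl-4-pentyl-3,4,8,9-tetrahydro-2H,10H-pyrano[2,3-f]chromene-2,10-dione
Product: 14 (4S,8R,9R)-5-hydroxy-8,9-dimethyl-4-pentyl-3,4,8,9-tetrahydro-2H,10H-pyrano[2,3-f]chromene-2,10-dione
Conditions: 3 M HCl, THF, 40 °C
Reagents that add atoms: none
Why: Acid hydrolysis of the formaldehyde acetal; in aqueous acid the aryl lactone stays closed (lactonisation is favoured), and C3 cannot be harmed because the trans chromanone is already the thermodynamic epimer.

Step 8
Reactants: 15 (1S,5S)-4,6,6-trimethylbicyclo[3.1.1]hept-3-en-2-one ((1S,5S)-verbenone)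
Product: 16 (1S,3R)-3-acetyl-2,2-dimethylcyclobutane-1-carboxylic acid
Conditions: RuCl3·xH2O (2 mol %), NaIO4 (4.1 equiv), EtOAc/MeCN/H2O, rt
Reagents that add atoms: sodium periodate, [Na+].[O-]I(=O)(=O)=O; water, O
Why: Ruthenium tetroxide cleavage of the enone double bond gives the methyl ketone and an α-keto acid that is oxidised further with loss of one carbon; both ring substituents come from the bridge of the bicycle, so they are necessarily cis and keep the configuration of 15.

Step 9
Reactants: 16 (1S,3R)-3-acetyl-2,2-dimethylcyclobutane-1-carboxylic acid
Product: 17 methyl (1S,3R)-3-acetyl-2,2-dimethylcyclobutane-1-carboxylate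
Conditions: MeI, KHCO3, DMF, rt
Reagents that add atoms: iodomethane, CI
Why: SN2 alkylation of the carboxylate; hydrogencarbonate is too weak a base to enolise the ketone, so the acetyl-bearing centre should not epimerise.

Step 10
Reactants: 17 methyl (1S,3R)-3-acetyl-2,2-dimethylcyclobutane-1-carboxylate
Product: 18 methyl (1S,3S)-2,2-dimethyl-3-(prop-1-en-2-yl)cyclobutane-1-carboxylate
Conditions: Zn, CH2Br2, TiCl4, THF/CH2Cl2, 0 °C → rt
Reagents that add atoms: dibromomethane, BrCBr
Why: Lombardo–Takai methylenation; the titanium-activated geminal dizinc reagent is non-basic and selective for ketones over esters, so the isopropenyl group is formed without epimerising the adjacent ring carbon (the descriptor changes from R to S only because the priorities change).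

Step 11
Reactants: 18 methyl (1S,3S)-2,2-dimethyl-3-(prop-1-en-2-yl)cyclobutane-1-carboxylate
Product: 20 (1S,3S)-2,2-dimethyl-3-(prop-1-en-2-yl)cyclobutane-1-carbaldehyde, via aluminium hemiacetal 19 (not isolated)
Conditions: i-Bu2AlH (1.1 equiv), CH2Cl2, −78 °C; then MeOH, aq. KNaC4H4O6 (potassium sodium tartrate)
Reagents that add atoms: none
Why: Partial reduction of an ester with diisobutylaluminium hydride; the tetrahedral aluminium hemiacetal, shielded by the neighbouring gem-dimethyl carbon, should persist at −78 °C and release the aldehyde only on work-up; the volatile, epimerisable aldehyde is used at once as a solution.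

Step 12
Reactants: 14 (4S,8R,9R)-5-hydroxy-8,9-dimethyl-4-pentyl-3,4,8,9-tetrahydro-2H,10H-pyrano[2,3-f]chromene-2,10-dione; 20 (1S,3S)-2,2-dimethyl-3-(prop-1-en-2-yl)cyclobutane-1-carbaldehyde
Product: 22 (4S,8R,9R)-6-{[(1R,3S)-2,2-dimethyl-3-(prop-1-en-2-yl)cyclobutyl]methyl}-5-hydroxy-8,9-dimethyl-4-pentyl-3,4,8,9-tetrahydro-2H,10H-pyrano[2,3-f]chromene-2,10-dione, via benzodioxaborin 21 (not isolated)
Conditions: PhB(OH)2 (1.2 equiv), EtCO2H (0.3 equiv), toluene, reflux, Dean–Stark trap; then Et3SiH (3 equiv), Me3SiOTf (0.2 equiv), 2,6-di-tert-butyl-4-methylpyridine (0.3 equiv), CH2Cl2, −78 → −30 °C; aq. NaHCO3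
Reagents that add atoms: none
Why: Boron-templated ortho-alkylation of a phenol: the aryloxyboron species delivers the aldehyde to the ortho carbon through a six-membered transition state, and C8 is the only free ortho position, so the cyclic boronate 21 forms regiospecifically; ionisation of its benzylic C–O bond and hydride transfer from the silane (ionic hydrogenation) then leave the CH2 link, with a hindered pyridine keeping the medium free of protic acid for the sake of the isopropenyl group.

Step 13
Reactants: 22 (4S,8R,9R)-6-{[(1R,3S)-2,2-dimethyl-3-(prop-1-en-2-yl)cyclobutyl]methyl}-5-hydroxy-8,9-dimethyl-4-pentyl-3,4,8,9-tetrahydro-2H,10H-pyrano[2,3-f]chromene-2,10-dione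
Product: 23 (4S,6R,8R,9R)-6-{[(1R,3S)-2,2-dimethyl-3-(prop-1-en-2-yl)cyclobutyl]methyl}-8,9-dimethyl-6-(3-methylbut-2-en-1-yl)-4-pentyl-3,4,8,9-tetrahydro-2H-pyrano[2,3-f]chromene-2,5,10(6H)-trione
Conditions: Pd2(dba)3 (2.5 mol %), N,N'-[(1R,2R)-cyclohexane-1,2-diyl]bis[2-(diphenylphosphanyl)benzamide] (7.5 mol %), 3-methylbut-2-en-1-yl acetate (1.5 equiv), Cs2CO3 (1.1 equiv), 1,4-dioxane, rt
Reagents that add atoms: 3-methylbut-2-en-1-yl acetate, CC(C)=CCOC(C)=O
Why: Tsuji–Trost asymmetric allylic alkylation with dearomatisation: the caesium phenoxide attacks the less hindered CH2 terminus of the palladium-bound prenyl group; O-prenylation is reversible under zerovalent palladium while C-alkylation is not, C8 (between O7 and the ether O1, carrying a primary alkyl) is favoured over C6 (next to the acylated O5 and carrying a ring-bound secondary carbon), and the chiral pocket of the ligand selects the face of C8 to give the (R) quaternary centre.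

Step 14
Reactants: 23 (4S,6R,8R,9R)-6-{[(1R,3S)-2,2-dimethyl-3-(prop-1-en-2-yl)cyclobutyl]methyl}-8,9-dimethyl-6-(3-methylbut-2-en-1-yl)-4-pentyl-3,4,8,9-tetrahydro-2H-pyrano[2,3-f]chromene-2,5,10(6H)-trione
Product: 24 (3S)-3-[(2R,3R,8R)-8-{[(1R,3S)-2,2-dimethyl-3-(prop-1-en-2-yl)cyclobutyl]methyl}-5-hydroxy-2,3-dimethyl-8-(3-methylbut-2-en-1-yl)-4,7-dioxo-3,4,7,8-tetrahydro-2H-chromen-6-yl]octanoic acid
Conditions: LiOH (3 equiv), THF/H2O, 0 °C; then 1 M HCl to pH 3, 0 °C
Reagents that add atoms: lithium hydroxide, [Li+].[OH-]
Why: Saponification of an enol lactone that is a vinylogous anhydride and therefore opens quickly at 0 °C; once opened, the triketone is present as its delocalised enolate, which lowers the acidity of C3–H and makes O1 a poor leaving group, so ring B should survive; cold acidification gives the enol acid.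

## Compound list

1 | benzene-1,3,5-triol (phloroglucinol) | Oc1cc(O)cc(O)c1 | starting material
2 | ethyl 3-oxooctanoate | CCCCCC(=O)CC(=O)OCC | starting material
3 | 5,7-dihydroxy-4-pentyl-2H-chromen-2-one | CCCCCC1=CC(=O)Oc2cc(O)cc(O)c12 | intermediate
4 | 4-pentyl-5,7-bis[(trimethylsilyl)oxy]-2H-chromen-2-one | CCCCCC1=CC(=O)Oc2cc(O[Si](C)(C)C)cc(O[Si](C)(C)C)c12 | intermediate (not isolated)
5 | (4S)-4-pentyl-2-[(4,4,5,5-tetramethyl-1,3,2-dioxaborolan-2-yl)oxy]-5,7-bis[(trimethylsilyl)oxy]-4H-chromene | CCCCC[C@H]1C=C(OB2OC(C)(C)C(C)(C)O2)Oc2cc(O[Si](C)(C)C)cc(O[Si](C)(C)C)c12 | intermediate (not isolated)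
6 | (4S)-5,7-dihydroxy-4-pentylchroman-2-one | CCCCC[C@H]1CC(=O)Oc2cc(O)cc(O)c12 | intermediate
7 | N-{[(4S)-5,7-dihydroxy-2-oxo-4-pentylchroman-8-yl]methylidene}-N-methylmethanaminium chloride | CCCCC[C@H]1CC(=O)Oc2c(C=[N+](C)C)c(O)cc(O)c12.[Cl-] | intermediate (not isolated)
8 | (4S)-5,7-dihydroxy-2-oxo-4-pentylchromane-8-carbaldehyde | CCCCC[C@H]1CC(=O)Oc2c(C=O)c(O)cc(O)c12 | intermediate
9 | (4S)-7-hydroxy-5-(methoxymethoxy)-2-oxo-4-pentylchromane-8-carbaldehyde | CCCCC[C@H]1CC(=O)Oc2c(C=O)c(O)cc(OCOC)c12 | intermediate
10 | (S)-but-3-en-2-ol | C=C[C@H](C)O | starting material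
11 | (4S)-7-[(2R)-but-3-en-2-yloxy]-5-(methoxymethoxy)-2-oxo-4-pentylchromane-8-carbaldehyde | O=Cc1c(O[C@H](C)C=C)cc(OCOC)c2c1OC(=O)C[C@@H]2CCCCC | intermediate (precursor of the key step)
12 | (4S,8R,9S)-5-(methoxymethoxy)-8,9-dimethyl-4-pentyl-3,4,8,9-tetrahydro-2H,10H-pyrano[2,3-f]chromene-2,10-dione (cis-2,3-dimethylchromanone) | CCCCC[C@H]1CC(=O)Oc2c1c(OCOC)cc3O[C@H](C)[C@H](C)C(=O)c23 | intermediate (not isolated)
13 | (4S,8R,9R)-5-(methoxymethoxy)-8,9-dimethyl-4-pentyl-3,4,8,9-tetrahydro-2H,10H-pyrano[2,3-f]chromene-2,10-dione (trans-2,3-dimethylchromanone) | CCCCC[C@H]1CC(=O)Oc2c1c(OCOC)cc3O[C@H](C)[C@@H](C)C(=O)c23 | intermediate (product of the key step)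
14 | (4S,8R,9R)-5-hydroxy-8,9-dimethyl-4-pentyl-3,4,8,9-tetrahydro-2H,10H-pyrano[2,3-f]chromene-2,10-dione | CCCCC[C@H]1CC(=O)Oc2c1c(O)cc3O[C@H](C)[C@@H](C)C(=O)c23 | intermediate
15 | (1S,5S)-4,6,6-trimethylbicyclo[3.1.1]hept-3-en-2-one ((1S,5S)-verbenone) | CC1=CC(=O)[C@H]2C[C@@H]1C2(C)C | starting material
16 | (1S,3R)-3-acetyl-2,2-dimethylcyclobutane-1-carboxylic acid | CC(=O)[C@@H]1C[C@H](C(=O)O)C1(C)C | intermediate
17 | methyl (1S,3R)-3-acetyl-2,2-dimethylcyclobutane-1-carboxylate | CC(=O)[C@@H]1C[C@H](C(=O)OC)C1(C)C | intermediate
18 | methyl (1S,3S)-2,2-dimethyl-3-(prop-1-en-2-yl)cyclobutane-1-carboxylate | C=C(C)[C@@H]1C[C@H](C(=O)OC)C1(C)C | intermediate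
19 | diisobutyl{methoxy[(1S,3S)-2,2-dimethyl-3-(prop-1-en-2-yl)cyclobutyl]methoxy}alane (either configuration at the acetal carbon) | C=C(C)[C@@H]1C[C@H](C(OC)O[Al](CC(C)C)CC(C)C)C1(C)C | intermediate (not isolated)
20 | (1S,3S)-2,2-dimethyl-3-(prop-1-en-2-yl)cyclobutane-1-carbaldehyde | C=C(C)[C@@H]1C[C@H](C=O)C1(C)C | intermediate
21 | cyclic phenylboronate (2-phenyl-4H-1,3,2-benzodioxaborin) spanning O7 and C8 of 14 (target locants), with the (1S,3S)-2,2-dimethyl-3-(prop-1-en-2-yl)cyclobutyl group on its C4 (either configuration at that carbon) | CCCCC[C@H]1CC(=O)Oc2c1c5OB(c6ccccc6)OC([C@H]4C[C@@H](C(C)=C)C4(C)C)c5c3O[C@H](C)[C@@H](C)C(=O)c23 | intermediate (not isolated)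
22 | (4S,8R,9R)-6-{[(1R,3S)-2,2-dimethyl-3-(prop-1-en-2-yl)cyclobutyl]methyl}-5-hydroxy-8,9-dimethyl-4-pentyl-3,4,8,9-tetrahydro-2H,10H-pyrano[2,3-f]chromene-2,10-dione | CCCCC[C@H]1CC(=O)Oc2c1c(O)c(C[C@H]4C[C@@H](C(C)=C)C4(C)C)c3O[C@H](C)[C@@H](C)C(=O)c23 | intermediate
23 | (4S,6R,8R,9R)-6-{[(1R,3S)-2,2-dimethyl-3-(prop-1-en-2-yl)cyclobutyl]methyl}-8,9-dimethyl-6-(3-methylbut-2-en-1-yl)-4-pentyl-3,4,8,9-tetrahydro-2H-pyrano[2,3-f]chromene-2,5,10(6H)-trione | C=C(C)[C@@H]1C[C@H](C[C@@]2(CC=C(C)C)C(=O)C3=C(OC(=O)C[C@@H]3CCCCC)C4=C2O[C@H](C)[C@@H](C)C4=O)C1(C)C | intermediate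
24 | (3S)-3-[(2R,3R,8R)-8-{[(1R,3S)-2,2-dimethyl-3-(prop-1-en-2-yl)cyclobutyl]methyl}-5-hydroxy-2,3-dimethyl-8-(3-methylbut-2-en-1-yl)-4,7-dioxo-3,4,7,8-tetrahydro-2H-chromen-6-yl]octanoic acid | C=C(C)[C@@H]1C[C@H](C[C@@]2(CC=C(C)C)C(=O)C([C@@H](CCCCC)CC(=O)O)=C(O)C3=C2O[C@H](C)[C@@H](C)C3=O)C1(C)C | target

## Step count and least certain steps

Total: 14 steps. Longest linear sequence: 10 steps (steps 1–7, 12, 13, 14, from 1); the cyclobutane branch (steps 8–11) joins at step 12.

**Step 6 (key step).**
- What may go wrong: the carbene may add only slowly to a formyl group that has an oxygen substituent on each ortho carbon. Slower processes could then take over: a thermal [3,3] shift of the butenyl ether to the free ortho carbon; non-productive acyl transfer from the aryl lactone to the carbene; and, in the product, base-induced opening and re-closure of ring B through β-elimination of the aryloxide, which would erode C2.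
- Fallback: a radical instead of a polar ring closure, setting out from 11. Pinnick oxidation (NaClO2, NaH2PO4, 2-methylbut-2-ene) gives the carboxylic acid F1. Diphenyl diselenide and tributylphosphine convert it into the Se-phenyl selenoester F2. Bu3SnH with azobisisobutyronitrile in benzene at 80 °C generates the aroyl radical, which closes 6-exo-trig onto the terminal alkene; hydrogen transfer to the primary radical gives the C3 methyl. The resulting pair 12/13 is converged with triethylamine, and the route is rejoined at 13.

**Step 13.**
- What may go wrong: poor facial selectivity at C8, because the ligand must distinguish the two faces of a phenoxide whose nearest stereocentres are two or more atoms away. Also possible are persistence of the O-prenyl ether, attack at C6, or attack through the substituted allyl terminus.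
- Fallback: give up catalyst control. Setting out from 22, LiOt-Bu and prenyl bromide in toluene at 0 °C (a lithium phenoxide in a non-polar solvent favours ortho C-alkylation) should give 23 together with its C8 epimer, (4S,6S,8R,9R)-6-{[(1R,3S)-2,2-dimethyl-3-(prop-1-en-2-yl)cyclobutyl]methyl}-8,9-dimethyl-6-(3-methylbut-2-en-1-yl)-4-pentyl-3,4,8,9-tetrahydro-2H-pyrano[2,3-f]chromene-2,5,10(6H)-trione F3. The two are diastereomers and are separated by chromatography; the route is rejoined at 23.

**Step 12.**
- What may go wrong: the templated addition may be slow because the phenol is deactivated by the para ketone. The carbon next to the formyl group of 20 may epimerise in hot acid. During the ionic reduction the C4 ketone may be over-reduced, or cationic side reactions may occur at the cyclobutylcarbinyl position or the isopropenyl group.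
- Fallback: an amine-catalysed three-component reductive alkylation under neutral conditions, setting out from 14 and 20. L-Proline (catalytic) and diethyl 2,6-dimethyl-1,4-dihydropyridine-3,5-dicarboxylate in CH2Cl2/EtOH at 40 °C: the iminium ion of 20 is attacked by C8, loss of the amine gives the ortho-quinone methide, and this takes hydride from the dihydropyridine. The route is rejoined at 22; this fallback makes no new compound (F0).

**Step 3.**
- What may go wrong: wrong regiochemistry, that is, attack at C6 (between the two hydroxyls) instead of C8, since both positions are activated by the same three oxygens.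
- Fallback: opening the lactone makes the aryl ring symmetric about the chain-bearing carbon, so 8 and its regioisomer are the two lactones of one hydroxy ester and the regiochemistry can be corrected afterwards. Setting out from 8 as obtained, mixed with (4S)-5,7-dihydroxy-2-oxo-4-pentylchromane-6-carbaldehyde F4, NaOMe (catalytic) in MeOH at 0 °C converts both into methyl (3S)-3-(3-formyl-2,4,6-trihydroxyphenyl)octanoate F5. Chloromethyl methyl ether (1 equiv) and i-Pr2NEt protect the single hydroxyl para to the formyl group, giving methyl (3S)-3-[3-formyl-2,4-dihydroxy-6-(methoxymethoxy)phenyl]octanoate F6. Heating in toluene with catalytic 2-hydroxypyridine and 4 Å molecular sieves closes the lactone onto the only free hydroxyl next to the chain, and the route is rejoined at 9.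

**Step 2.**
- What may go wrong: low enantioselectivity or stalled conversion, because the coumarin is electron-rich and its β-carbon is crowded by the peri silyloxy group; premature loss of the silyl ethers would also consume hydride.
- Fallback: set the centre by C–C bond formation instead of reduction. Setting out from 1, a chiral triazolium carbene converts oct-2-ynal (A7) into an unsaturated acyl azolium; 1 adds through a ring carbon to its β-carbon and the neighbouring hydroxyl closes the lactone (redox annulation). Because 1 is symmetric only one mono-annulation product is possible, and the route is rejoined at 6; this fallback makes no new compound (F0).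

## Further compounds

F1 | step 6 | (4S)-7-[(2R)-but-3-en-2-yloxy]-5-(methoxymethoxy)-2-oxo-4-pentylchromane-8-carboxylic acid | OC(=O)c1c(O[C@H](C)C=C)cc(OCOC)c2c1OC(=O)C[C@@H]2CCCCC
F2 | step 6 | Se-phenyl (4S)-7-[(2R)-but-3-en-2-yloxy]-5-(methoxymethoxy)-2-oxo-4-pentylchromane-8-carboselenoate | O=C([Se]c1ccccc1)c1c(O[C@H](C)C=C)cc(OCOC)c2c1OC(=O)C[C@@H]2CCCCC
F3 | step 13 | (4S,6S,8R,9R)-6-{[(1R,3S)-2,2-dimethyl-3-(prop-1-en-2-yl)cyclobutyl]methyl}-8,9-dimethyl-6-(3-methylbut-2-en-1-yl)-4-pentyl-3,4,8,9-tetrahydro-2H-pyrano[2,3-f]chromene-2,5,10(6H)-trione | C=C(C)[C@@H]1C[C@H](C[C@]2(CC=C(C)C)C(=O)C3=C(OC(=O)C[C@@H]3CCCCC)C4=C2O[C@H](C)[C@@H](C)C4=O)C1(C)C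
F0 | step 12 | none | none
F4 | step 3 | (4S)-5,7-dihydroxy-2-oxo-4-pentylchromane-6-carbaldehyde | CCCCC[C@H]1CC(=O)Oc2cc(O)c(C=O)c(O)c12
F5 | step 3 | methyl (3S)-3-(3-formyl-2,4,6-trihydroxyphenyl)octanoate | CCCCC[C@@H](CC(=O)OC)c1c(O)cc(O)c(C=O)c1O
F6 | step 3 | methyl (3S)-3-[3-formyl-2,4-dihydroxy-6-(methoxymethoxy)phenyl]octanoate | CCCCC[C@@H](CC(=O)OC)c1c(OCOC)cc(O)c(C=O)c1O
F0 | step 2 | none | none
A1 | alternative 1 | methyl (3S)-3-[(2R,3R,8R)-8-{[(1R,3S)-2,2-dimethyl-3-(prop-1-en-2-yl)cyclobutyl]methyl}-5-hydroxy-2,3-dimethyl-8-(3-methylbut-2-en-1-yl)-4,7-dioxo-3,4,7,8-tetrahydro-2H-chromen-6-yl]octanoate | C=C(C)[C@@H]1C[C@H](C[C@@]2(CC=C(C)C)C(=O)C([C@@H](CCCCC)CC(=O)OC)=C(O)C3=C2O[C@H](C)[C@@H](C)C3=O)C1(C)C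
A2 | alternative 1 | ring-A-open keto diester: (2R,3R)-2,3-dimethyl-2,3-dihydropyran-4-one carrying on C5 the 5-methoxy-5-oxo-3-pentylpentanoyl group and on C6 the quaternary carbon with prenyl, cyclobutylmethyl and methoxycarbonyl groups | C=C(C)[C@@H]1C[C@H](C[C@@](CC=C(C)C)(C(=O)OC)C2=C(C(=O)C[C@@H](CCCCC)CC(=O)OC)C(=O)[C@H](C)[C@@H](C)O2)C1(C)C
A3 | alternative 2 | (4S)-5,7-dihydroxy-4-pentylchroman-2-one (identical with 6) | CCCCC[C@H]1CC(=O)Oc2cc(O)cc(O)c12
A4 | alternative 2 | 2-(hept-1-en-2-yl)benzene-1,3,5-triol | C=C(CCCCC)c1c(O)cc(O)cc1O
A5 | alternative 2 | carbon monoxide | [C-]#[O+]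
A6 | alternative 3 | (4S,6R,8R,9R)-6-{[(1R,3S)-2,2-dimethyl-3-(prop-1-en-2-yl)cyclobutyl]methyl}-8,9-dimethyl-6-(3-methylbut-2-en-1-yl)-4-pentyl-3,4,8,9-tetrahydro-2H-pyrano[2,3-f]chromene-2,5,10(6H)-trione (identical with 23) | C=C(C)[C@@H]1C[C@H](C[C@@]2(CC=C(C)C)C(=O)C3=C(OC(=O)C[C@@H]3CCCCC)C4=C2O[C@H](C)[C@@H](C)C4=O)C1(C)C
A7 | alternative 3 | oct-2-ynal | CCCCCC#CC=O
A8 | alternative 3 | (2R,3R,8R)-8-{[(1R,3S)-2,2-dimethyl-3-(prop-1-en-2-yl)cyclobutyl]methyl}-5-hydroxy-2,3-dimethyl-8-(3-methylbut-2-en-1-yl)-2,3-dihydro-4H-chromene-4,7(8H)-dione | C=C(C)[C@@H]1C[C@H](C[C@@]2(CC=C(C)C)C(=O)C=C(O)C3=C2O[C@H](C)[C@@H](C)C3=O)C1(C)C
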